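## Retrosynthetic overview

1. Feature: the cyclohexene is numbered C1 (methyl-bearing alkene carbon), C2, C3 (ring A), C4 (aroyl of ring B), C5 (ring C), C6. Ring A is bonded to crowded C3 through C3', the carbon between the oxygenated carbons C2' and C4', and it carries the chalcone carbonyl on C1' next to C2'-OH. A C3-bound siloxyalkyne and a vinylketene with a masked acetyl terminus give exactly this 1-acyl-2,4-dioxy-3-alkyl pattern.
2. Key disconnection: ring A (bonds C2'–C3', C4'–C5', C1'–C2') goes back to a C3 (triisopropylsiloxy)ethynyl cyclohexene and (E)-1-diazo-4-(2-methyl-1,3-dioxolan-2-yl)but-3-en-2-one (Danheiser benzannulation).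
3. After it: C4–CH2OSi becomes the aldehyde, ring B aryllithium is added and the carbinol is oxidised. The acetyl group is unmasked and joined to protected 2,4-dihydroxybenzaldehyde by directed aldol and dehydration, followed by one global deprotection.
4. Before it: the ynol silyl ether comes from the terminal alkyne, and the C5–ring C bond from a decarboxylative Negishi arylation trans to C4. The cyclohexene, with C3/C4 cis and the absolute configuration, comes from an oxazolidinone-controlled endo Diels–Alder reaction of a silylated dienyne with a fumaroyl imide.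
5. Ring order: cyclohexene formed, ring C attached, ring A built, ring B attached, chalcone ring attached.

Key step: step 16

Assumption: the drawn enantiomer has the C3 and C4 substituents cis and the C4 and C5 substituents trans, (3S,4R,5S) in the locants above. These locants, the primed locants of ring A and "core" for 1-methylcyclohex-1-ene are used for every intermediate, and compounds marked starting material are taken as commercial.

## Route

Step 1
Reactants: 1 3-(trimethylsilyl)prop-2-ynal; 2 1-(triphenyl-λ5-phosphanylidene)propan-2-one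
Product: 3 (E)-6-(trimethylsilyl)hex-3-en-5-yn-2-one
Conditions: CH2Cl2, 0 °C to rt
Reagents that add atoms: none
Why: The Wittig reaction of a stabilised acyl ylide with an aldehyde is E-selective and leaves the alkynylsilane alone, and any Z isomer can be removed by chromatography.

Step 2
Reactants: 3 (E)-6-(trimethylsilyl)hex-3-en-5-yn-2-one
Product: 4 (E)-trimethyl(5-methylhexa-3,5-dien-1-yn-1-yl)silane
Conditions: Ph3PCH3Br, n-BuLi, THF, 0 °C; then 3, −78 °C to rt
Reagents that add atoms: methyltriphenylphosphonium bromide, C[P+](c1ccccc1)(c1ccccc1)c1ccccc1.[Br-]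
Why: Wittig methylenation takes place at the ketone carbonyl of the enone, so the E alkene and the C–Si bond are kept and the 1-alkynyl-3-methylbuta-1,3-diene (future C3, C2, C1, C6) is completed.

Step 3
Reactants: 5 (E)-4-tert-butoxy-4-oxobut-2-enoic acid (mono-tert-butyl fumarate); 6 (S)-4-benzyl-1,3-oxazolidin-2-one
Product: 8 tert-butyl (E)-4-[(S)-4-benzyl-2-oxo-1,3-oxazolidin-3-yl]-4-oxobut-2-enoate, via mixed pivalic anhydride 7 (not isolated)
Conditions: PivCl, Et3N, THF, −20 °C; then 6, LiCl, −20 °C to rt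
Reagents that add atoms: none
Why: Acylation of the oxazolidinone through a mixed pivalic anhydride with Et3N and LiCl is the standard mild route to N-enoyl imides, attack going to the less hindered fumaroyl carbonyl without loss of the E geometry.

Step 4
Reactants: 4 (E)-trimethyl(5-methylhexa-3,5-dien-1-yn-1-yl)silane; 8 fumaroyl imide
Product: 9 (3S,4S,5S)-cycloadduct: core with C3 C≡C–SiMe3; C4 C(=O)-[(S)-4-benzyl-2-oxooxazolidin-3-yl] cis to C3; C5 CO2t-Bu trans to C4
Conditions: Et2AlCl (2.2 equiv), 4 (2 equiv), CH2Cl2, −78 to −30 °C; 1 M HCl quench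
Reagents that add atoms: none
Why: In this auxiliary-controlled, Lewis acid promoted Diels–Alder reaction Et2AlCl ties both imide carbonyls into a cationic s-cis chelate whose face opposite the benzyl group is open (absolute configuration at C4), the nucleophilic CH2 terminus of 4 bonds to the carbon beta to the imide so that the alkynyl-bearing terminus becomes C3 next to C4, the endo position of the chelated imide sets C3 and C4 cis, and the E geometry of 8 sets C4 and C5 trans.

Step 5
Reactants: 9 cycloadduct
Product: 11 (3S,4S,5S)-C5 carboxylic acid (C3 and C4 groups as in 9), via trimethylsilyl ester 10 (not isolated)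
Conditions: TMSOTf (3 equiv), 2,6-lutidine (4 equiv), CH2Cl2, 0 °C to rt; aq citric acid work-up
Reagents that add atoms: none
Why: Silyl triflate mediated cleavage of a tert-butyl ester (loss of isobutene, hydrolysis of silyl ester 10 on work-up) needs no protic acid, so the trisubstituted alkene, the imide, the alkynylsilane and the three stereocentres should be kept.

Step 6
Reactants: 11 C5 carboxylic acid
Product: 12 (3S,4S,5S)-C5 N-phthalimidoyl (redox-active) ester (C3 and C4 groups as in 9)
Conditions: N-hydroxyphthalimide, DIC, DMAP (10 mol%), CH2Cl2, rt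
Reagents that add atoms: N-hydroxyphthalimide, O=C1c2ccccc2C(=O)N1O
Why: Steglich-type carbodiimide esterification with N-hydroxyphthalimide turns the C5 acid into a redox-active ester under neutral conditions that do not enolise C4.

Step 7
Reactants: 13 4-bromoresorcinol
Product: 14 1-bromo-2,4-bis(methoxymethoxy)benzene
Conditions: MOMCl (2.5 equiv), i-Pr2NEt, CH2Cl2, 0 °C to rt
Reagents that add atoms: chloromethyl methyl ether, COCCl
Why: Double O-alkylation of the phenols with MOMCl and a tertiary amine gives acetal ethers that tolerate the organolithium, hydride, fluoride and base steps to come.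

Step 8
Reactants: 12 redox-active ester; 14 1-bromo-2,4-bis(methoxymethoxy)benzene
Product: 17 (3S,4R,5S)-C5 aryl imide: core with C3 C≡C–SiMe3; C4 imide cis to C3; C5 2,4-bis(methoxymethoxy)phenyl (ring C) trans to C4, via aryllithium 15 (not isolated), via arylzinc chloride 16 (not isolated)
Conditions: 14 (3 equiv), n-BuLi, THF, −78 °C; ZnCl2, −78 °C to rt; then 12, NiCl2·glyme (20 mol%), 4,4'-di-tert-butyl-2,2'-bipyridine (40 mol%), THF/DMF, rt
Reagents that add atoms: none
Why: In this nickel-catalysed decarboxylative Negishi arylation electron transfer to 12 releases CO2 and phthalimide anion, and the planar C5 radical is taken up by the arylnickel species on the face away from the C4 imide and the pseudoaxial C3 alkyne, so ring C is set trans to C4 independently of the former C5 configuration.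

Step 9
Reactants: 17 C5 aryl imide
Product: 18 (3S,4R,5S)-alcohol: core with C3 C≡C–SiMe3; C4 CH2OH cis to C3; C5 ring C trans to C4
Conditions: LiBH4, MeOH (1.1 equiv), Et2O, 0 °C to rt
Reagents that add atoms: none
Why: LiBH4 reduction of the N-acyl oxazolidinone attacks the exocyclic carbonyl, returns auxiliary 6 and brings C4 to the alcohol level, where it can neither epimerise nor react with the acetylide, ynolate and phenol that appear later.

Step 10
Reactants: 18 silylalkyne alcohol
Product: 19 (3S,4R,5S)-alkynol: core with C3 C≡CH; C4 CH2OH; C5 ring C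
Conditions: K2CO3 (0.3 equiv), MeOH, rt
Reagents that add atoms: none
Why: Carbonate-catalysed methanolysis of the C(sp)–Si bond is a standard protiodesilylation, too weakly basic to isomerise the skipped enyne at C3.

Step 11
Reactants: 19 alkynol
Product: 22 (3S,4R,5S)-siloxyalkyne: core with C3 C≡C–OSi(i-Pr)3; C4 CH2OSi(i-Pr)3 cis to C3; C5 ring C trans to C4, via dilithio alkoxide acetylide 20 (not isolated), via lithium ynolate 21 (not isolated)
Conditions: n-BuLi (2.1 equiv), THF, −78 °C; LiOOt-Bu (from t-BuOOH and LiHMDS, THF, −78 °C), −78 to 0 °C; TIPSOTf (2.5 equiv), −78 to 0 °C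
Reagents that add atoms: tert-butyl hydroperoxide, CC(C)(C)OO; triisopropylsilyl triflate, CC(C)[Si](C(C)C)(C(C)C)OS(=O)(=O)C(F)(F)F
Why: Oxidation of a lithium acetylide with lithium tert-butyl peroxide (oxygen transfer with loss of tert-butoxide) gives the lithium ynolate, which the bulky silyl triflate traps on oxygen and not on carbon, and the C4 alkoxide is silylated in the same operation so that no separate protection is needed.

Step 12
Reactants: 23 methyl (E)-4-oxopent-2-enoate
Product: 24 methyl (E)-3-(2-methyl-1,3-dioxolan-2-yl)prop-2-enoate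
Conditions: TMSOCH2CH2OTMS (1.5 equiv), TMSOTf (5 mol%), CH2Cl2, −78 to −20 °C; pyridine quench
Reagents that add atoms: 1,2-bis(trimethylsilyloxy)ethane, C[Si](C)(C)OCCO[Si](C)(C)C
Why: Silyl triflate catalysed ketalisation with the bis(silyl) glycol (Noyori conditions) is aprotic, so conjugate addition of glycol to the doubly activated alkene is avoided and the alkene stays in conjugation with the ester.

Step 13
Reactants: 24 ketal ester
Product: 25 (E)-N-methoxy-N-methyl-3-(2-methyl-1,3-dioxolan-2-yl)prop-2-enamide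
Conditions: MeNH(OMe)·HCl (1.5 equiv), i-PrMgCl (3 equiv), THF, −20 to 0 °C
Reagents that add atoms: N,O-dimethylhydroxylamine hydrochloride, CNOC.Cl
Why: Aminolysis of the ester with the magnesium amide of N,O-dimethylhydroxylamine gives the Weinreb amide, 1,4-addition being disfavoured by the quaternary carbon at the beta position.

Step 14
Reactants: 25 Weinreb amide
Product: 26 (E)-4-(2-methyl-1,3-dioxolan-2-yl)but-3-en-2-one
Conditions: MeMgBr (1.3 equiv), THF, −78 to 0 °C; aq NH4Cl
Reagents that add atoms: methylmagnesium bromide, C[Mg]Br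
Why: In the Weinreb ketone synthesis the chelated tetrahedral adduct of MeMgBr survives until the quench, so neither over-addition nor conjugate addition to the enone can occur.

Step 15
Reactants: 26 methyl enone
Product: 29 (E)-1-diazo-4-(2-methyl-1,3-dioxolan-2-yl)but-3-en-2-one, via lithium enolate 27 (not isolated), via trifluoroacetyl ketone 28 (not isolated)
Conditions: LiHMDS (1.1 equiv), THF, −78 °C; CF3CO2CH2CF3; cold 1 M HCl wash; then MsN3, Et3N, H2O (1 equiv), MeCN, rt
Reagents that add atoms: methanesulfonyl azide, CS(=O)(=O)N=[N+]=[N-]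
Why: Detrifluoroacetylative diazo transfer (Regitz type) works on the kinetic methyl enolate, whose trifluoroacetylation activates the position for N2 transfer from MsN3 with loss of the trifluoroacetyl group, and it is chosen because acylation of diazomethane with the enoyl chloride would suffer from dipolar cycloaddition to the conjugated alkene.

Step 16
Reactants: 22 siloxyalkyne; 29 diazoketone
Product: 34 (3S,4R,5S)-ring A phenol: core with C3 aryl [C1' 2-methyl-1,3-dioxolan-2-yl; C2' OH; C3' bonded to C3; C4' OSi(i-Pr)3]; C4 CH2OSi(i-Pr)3 cis to C3; C5 ring C trans to C4, via vinylketene 30 (not isolated), via vinylcyclobutenone 31 (not isolated), via dienylketene 32 (not isolated), via cyclohexadienone 33 (not isolated)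
Conditions: 29 (2 equiv, two portions), ClCH2CH2Cl, hν (300 nm), rt until N2 evolution stops; then 80 °C
Reagents that add atoms: none
Why: Light expels N2 from 29 and the alkenyl group migrates (photochemical Wolff rearrangement) to give vinylketene 30, whose carbonyl carbon is attacked by the nucleophilic alkyne carbon of 22 (the one bonded to C3, polarised by the siloxy group) in a [2+2] cycloaddition that gives the 4-alkenyl-3-siloxycyclobutenone 31. Heating opens 31 by reversible four-electron electrocyclic cleavage to dienylketene 32, and ring A closes by six-electron electrocyclisation of the ketene carbon onto the alkene terminus that carries the dioxolane, after which dienone 33 tautomerises to phenol 34. This is the Danheiser benzannulation in its diazoketone variant, for which triisopropylsiloxyalkynes on secondary ring carbons are established partners that give 2-alkylresorcinol monosilyl ethers, only the ketal-bearing vinylketene being new. No lasting stereocentre is formed, since the sp3 carbons of 31 and 33 vanish on aromatisation, and C3, C4 and C5 carry no acidic or light-absorbing group under these neutral conditions. The selectivity needed is the orientation of the [2+2] step, which the O–Si donor secures, so that C3 ends between the phenol carbon C2' and the silyloxy carbon C4' with the masked acetyl on C1', and the far higher nucleophilicity of the ynol ether keeps the ketene away from the C1=C2 alkene. C4 is carried as CH2OSi(i-Pr)3 because an acyl group there would be attacked by the acetylide of step 11 and by the cis phenol that this step sets free.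

Step 17
Reactants: 34 ring A phenol
Product: 36 (3S,4R,5S)-C2' MOM ether (C4' OSi(i-Pr)3 and C4 CH2OSi(i-Pr)3 kept), via sodium phenoxide 35 (not isolated)
Conditions: NaH, DMF, 0 °C; then MOMCl, 0 °C to rt
Reagents that add atoms: chloromethyl methyl ether, COCCl
Why: Williamson-type alkylation of the hindered sodium phenoxide with the small electrophile MOMCl caps the phenol next to the dioxolane, which lowers the acid lability of the ketal, while both silyl ethers tolerate NaH.

Step 18
Reactants: 36 bis(silyl) MOM ether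
Product: 37 (3S,4R,5S)-C4' phenol with C4 CH2OH (C2' OMOM and dioxolane kept)
Conditions: TBAF (3 equiv), THF, 0 °C to rt; aq NH4Cl
Reagents that add atoms: none
Why: Fluoride cleaves the aryl and the primary alkyl triisopropylsilyl ethers through pentacoordinate silicon, and MOM ethers, dioxolane and alkene are inert to it.

Step 19
Reactants: 37 phenol alcohol
Product: 38 (3S,4R,5S)-alcohol with ring A as C2',C4'-bis(MOM) ether and C4 CH2OH free
Conditions: MOMCl (1.1 equiv), K2CO3, acetone, 0 °C to rt
Reagents that add atoms: chloromethyl methyl ether, COCCl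
Why: In this chemoselective Williamson-type alkylation K2CO3 ionises only the phenol, whose phenoxide outruns the neutral, beta-branched primary alcohol for the single equivalent of MOMCl.

Step 20
Reactants: 38 primary alcohol
Product: 39 (3S,4R,5S)-C4 carbaldehyde
Conditions: Dess–Martin periodinane, pyridine, CH2Cl2, 0 °C to rt
Reagents that add atoms: none
Why: Dess–Martin oxidation buffered with pyridine stops at the aldehyde, is compatible with ketal, MOM ethers and electron-rich arenes, and is mild enough not to epimerise C4.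

Step 21
Reactants: 14 1-bromo-2,4-bis(methoxymethoxy)benzene
Product: 41 1-bromo-3-iodo-2,4-bis(methoxymethoxy)benzene, via 3-lithio arene 40 (not isolated)
Conditions: LDA (1.1 equiv), THF, −78 °C; then I2
Reagents that add atoms: iodine, II
Why: Directed ortho-metalation with LDA removes the proton between the two MOM ethers (doubly coordinated, most acidic and not ortho to bromine, so neither aryne formation nor bromine–lithium exchange occurs) and iodine quenches the aryllithium.

Step 22
Reactants: 42 3-methylbut-1-yne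
Product: 43 (E)-4,4,5,5-tetramethyl-2-(3-methylbut-1-en-1-yl)-1,3,2-dioxaborolane
Conditions: pinacolborane, Cp2Zr(H)Cl (5 mol%), CH2Cl2, sealed tube, rt
Reagents that add atoms: pinacolborane, B1OC(C)(C)C(C)(C)O1
Why: Zirconium-catalysed hydroboration of the terminal alkyne with pinacolborane is a syn, anti-Markovnikov addition and gives the E alkenylboronate.

Step 23
Reactants: 41 bromo iodide; 43 alkenylboronate
Product: 44 1-bromo-2,4-bis(methoxymethoxy)-3-[(E)-3-methylbut-1-en-1-yl]benzene
Conditions: Pd(PPh3)4 (5 mol%), K2CO3, dioxane/H2O, 80 °C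
Reagents that add atoms: none
Why: Suzuki–Miyaura coupling takes place at the C–I bond, which adds oxidatively to Pd(PPh3)4 much faster than the C–Br bond, with retention of the E geometry of the boronate.

Step 24
Reactants: 44 ring B bromide; 39 C4 carbaldehyde
Product: 46 (3S,4R,5S)-C4 aryl carbinol (ring B attached; both carbinol epimers), via aryllithium 45 (not isolated)
Conditions: 44 (1.5 equiv), n-BuLi, THF, −78 °C; then 39, −78 °C; aq NH4Cl
Reagents that add atoms: none
Why: Bromine–lithium exchange is faster than any addition of n-BuLi to the styrene, 1,2-addition of the aryllithium to the aldehyde at −78 °C outruns enolisation at C4, and the new carbinol centre need not be controlled because step 25 erases it.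

Step 25
Reactants: 46 aryl carbinol
Product: 47 (3S,4R,5S)-C4 aryl ketone with ring A still as dioxolane
Conditions: Dess–Martin periodinane, pyridine, CH2Cl2, rt
Reagents that add atoms: none
Why: Dess–Martin oxidation converts both carbinol epimers into the single aryl ketone and does not touch the styrene or the ring alkene.

Step 26
Reactants: 47 ketal ketone
Product: 48 (3S,4R,5S)-diketone with C1' acetyl on ring A
Conditions: PPTS (20 mol%), acetone/H2O (9:1), rt
Reagents that add atoms: water, O
Why: Mild acid-catalysed hydrolysis opens the electron-rich aryl ketal far faster than the aryl MOM acetals, so only the acetyl group is unmasked.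

Step 27
Reactants: 49 2,4-dihydroxybenzaldehyde
Product: 50 2,4-bis(methoxymethoxy)benzaldehyde
Conditions: MOMCl (3 equiv), K2CO3, acetone, reflux
Reagents that add atoms: chloromethyl methyl ether, COCCl
Why: Williamson-type alkylation with excess reagent and heating also caps the hydrogen-bonded ortho phenol.

Step 28
Reactants: 48 diketone; 50 2,4-bis(methoxymethoxy)benzaldehyde
Product: 52 (3S,4R,5S)-beta-hydroxy ketone (aldol; both carbinol epimers), via lithium enolate 51 (not isolated)
Conditions: LiHMDS (1.05 equiv), THF, −78 °C; then 50, −78 °C; AcOH quench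
Reagents that add atoms: none
Why: In this directed aldol addition LiHMDS takes a proton kinetically from the open acetyl methyl group and not the tertiary C4–H flanked by two arylated carbons, so C4 is not epimerised, and the carbinol centre is erased in step 29.

Step 29
Reactants: 52 aldol
Product: 54 octakis(methoxymethyl) ether of artonin C, via mesylate 53 (not isolated)
Conditions: MsCl, Et3N, CH2Cl2, 0 °C to rt
Reagents that add atoms: none
Why: Mesylation followed by E1cB elimination gives the conjugated enone in its more stable E geometry under amine base too weak to enolise the hindered C4 ketone.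

Step 30
Reactants: 54 octakis(methoxymethyl) ether
Product: 56 artonin C, via octakis(trimethylsilyl) ether 55 (not isolated)
Conditions: TMSOTf (24 equiv), 2,2'-bipyridyl (36 equiv), MeCN, 0 °C to rt; then H2O, rt
Reagents that add atoms: none
Why: Silyl triflate and bipyridyl exchange aryl MOM ethers for aryl silyl ethers that water cleaves, so all eight acetals are removed without a Brønsted acid, which avoids ketalisation of the C4 ketone by the flanking phenols, closure of the 2'-hydroxychalcone to a flavanone and protonation of the alkenes.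

## Compound list

1 | 3-(trimethylsilyl)prop-2-ynal | C[Si](C)(C)C#CC=O | starting material
2 | 1-(triphenyl-λ5-phosphanylidene)propan-2-one | CC(=O)C=P(c1ccccc1)(c1ccccc1)c1ccccc1 | starting material
3 | (E)-6-(trimethylsilyl)hex-3-en-5-yn-2-one | CC(=O)/C=C/C#C[Si](C)(C)C | intermediate
4 | (E)-trimethyl(5-methylhexa-3,5-dien-1-yn-1-yl)silane | CC(=C)/C=C/C#C[Si](C)(C)C | intermediate
5 | (E)-4-tert-butoxy-4-oxobut-2-enoic acid | CC(C)(C)OC(=O)/C=C/C(=O)O | starting material
6 | (S)-4-benzyl-1,3-oxazolidin-2-one | O=C1OC[C@H](Cc2ccccc2)N1 | starting material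
7 | mixed pivalic anhydride of 5 | CC(C)(C)OC(=O)/C=C/C(=O)OC(=O)C(C)(C)C | intermediate
8 | tert-butyl (E)-4-[(S)-4-benzyl-2-oxo-1,3-oxazolidin-3-yl]-4-oxobut-2-enoate | CC(C)(C)OC(=O)/C=C/C(=O)N1[C@@H](Cc2ccccc2)COC1=O | intermediate
9 | (3S,4S,5S)-cycloadduct (C3 silylethynyl, C4 imide, C5 tert-butyl ester) | CC1=C[C@H](C#C[Si](C)(C)C)[C@H](C(=O)N2[C@@H](Cc3ccccc3)COC2=O)[C@@H](C(=O)OC(C)(C)C)C1 | intermediate
10 | (3S,4S,5S)-C5 trimethylsilyl ester | CC1=C[C@H](C#C[Si](C)(C)C)[C@H](C(=O)N2[C@@H](Cc3ccccc3)COC2=O)[C@@H](C(=O)O[Si](C)(C)C)C1 | intermediate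
11 | (3S,4S,5S)-C5 carboxylic acid | CC1=C[C@H](C#C[Si](C)(C)C)[C@H](C(=O)N2[C@@H](Cc3ccccc3)COC2=O)[C@@H](C(=O)O)C1 | intermediate
12 | (3S,4S,5S)-C5 N-phthalimidoyl ester | CC1=C[C@H](C#C[Si](C)(C)C)[C@H](C(=O)N2[C@@H](Cc3ccccc3)COC2=O)[C@@H](C(=O)ON2C(=O)c3ccccc3C2=O)C1 | intermediate
13 | 4-bromoresorcinol | Oc1ccc(Br)c(O)c1 | starting material
14 | 1-bromo-2,4-bis(methoxymethoxy)benzene | COCOc1ccc(Br)c(OCOC)c1 | intermediate
15 | 2,4-bis(methoxymethoxy)phenyllithium | COCOc1ccc([Li])c(OCOC)c1 | intermediate
16 | 2,4-bis(methoxymethoxy)phenylzinc chloride | COCOc1ccc([Zn]Cl)c(OCOC)c1 | intermediate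
17 | (3S,4R,5S)-C5 aryl imide | CC1=C[C@H](C#C[Si](C)(C)C)[C@H](C(=O)N2[C@@H](Cc3ccccc3)COC2=O)[C@@H](c2ccc(OCOC)cc2OCOC)C1 | intermediate
18 | (3S,4R,5S)-C4 hydroxymethyl silylalkyne | CC1=C[C@H](C#C[Si](C)(C)C)[C@H](CO)[C@@H](c2ccc(OCOC)cc2OCOC)C1 | intermediate
19 | (3S,4R,5S)-alkynol | CC1=C[C@H](C#C)[C@H](CO)[C@@H](c2ccc(OCOC)cc2OCOC)C1 | intermediate
20 | dilithio alkoxide acetylide of 19 | CC1=C[C@H](C#C[Li])[C@H](CO[Li])[C@@H](c2ccc(OCOC)cc2OCOC)C1 | intermediate
21 | lithium ynolate (C4 lithium alkoxide) | CC1=C[C@H](C#CO[Li])[C@H](CO[Li])[C@@H](c2ccc(OCOC)cc2OCOC)C1 | intermediate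
22 | (3S,4R,5S)-siloxyalkyne (key precursor) | CC1=C[C@H](C#CO[Si](C(C)C)(C(C)C)C(C)C)[C@H](CO[Si](C(C)C)(C(C)C)C(C)C)[C@@H](c2ccc(OCOC)cc2OCOC)C1 | intermediate
23 | methyl (E)-4-oxopent-2-enoate | CC(=O)/C=C/C(=O)OC | starting material
24 | methyl (E)-3-(2-methyl-1,3-dioxolan-2-yl)prop-2-enoate | COC(=O)/C=C/C1(C)OCCO1 | intermediate
25 | (E)-N-methoxy-N-methyl-3-(2-methyl-1,3-dioxolan-2-yl)prop-2-enamide | CON(C)C(=O)/C=C/C1(C)OCCO1 | intermediate
26 | (E)-4-(2-methyl-1,3-dioxolan-2-yl)but-3-en-2-one | CC(=O)/C=C/C1(C)OCCO1 | intermediate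
27 | lithium enolate of 26 | C=C(O[Li])/C=C/C1(C)OCCO1 | intermediate
28 | (E)-1,1,1-trifluoro-6-(2-methyl-1,3-dioxolan-2-yl)hex-5-ene-2,4-dione | CC1(/C=C/C(=O)CC(=O)C(F)(F)F)OCCO1 | intermediate
29 | (E)-1-diazo-4-(2-methyl-1,3-dioxolan-2-yl)but-3-en-2-one (key precursor) | CC1(/C=C/C(=O)C=[N+]=[N-])OCCO1 | intermediate
30 | (E)-4-(2-methyl-1,3-dioxolan-2-yl)buta-1,3-dien-1-one | CC1(/C=C/C=C=O)OCCO1 | intermediate
31 | 2-(C3-cyclohexenyl)-3-siloxy-4-alkenylcyclobut-2-enone | CC1=C[C@H](C2=C(O[Si](C(C)C)(C(C)C)C(C)C)C(/C=C/C3(C)OCCO3)C2=O)[C@H](CO[Si](C(C)C)(C(C)C)C(C)C)[C@@H](c2ccc(OCOC)cc2OCOC)C1 | intermediate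
32 | dienylketene | CC1=C[C@H](C(=C=O)/C(O[Si](C(C)C)(C(C)C)C(C)C)=C\C=C\C2(C)OCCO2)[C@H](CO[Si](C(C)C)(C(C)C)C(C)C)[C@@H](c2ccc(OCOC)cc2OCOC)C1 | intermediate
33 | cyclohexa-2,4-dienone | CC1=C[C@H](C2=C(O[Si](C(C)C)(C(C)C)C(C)C)C=CC(C3(C)OCCO3)C2=O)[C@H](CO[Si](C(C)C)(C(C)C)C(C)C)[C@@H](c2ccc(OCOC)cc2OCOC)C1 | intermediate
34 | (3S,4R,5S)-ring A phenol (key product) | CC1=C[C@H](c2c(O[Si](C(C)C)(C(C)C)C(C)C)ccc(C3(C)OCCO3)c2O)[C@H](CO[Si](C(C)C)(C(C)C)C(C)C)[C@@H](c2ccc(OCOC)cc2OCOC)C1 | intermediate
35 | sodium phenoxide of 34 | CC1=C[C@H](c2c(O[Si](C(C)C)(C(C)C)C(C)C)ccc(C3(C)OCCO3)c2O[Na])[C@H](CO[Si](C(C)C)(C(C)C)C(C)C)[C@@H](c2ccc(OCOC)cc2OCOC)C1 | intermediate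
36 | (3S,4R,5S)-C2' MOM ether, bis(silyl) | CC1=C[C@H](c2c(O[Si](C(C)C)(C(C)C)C(C)C)ccc(C3(C)OCCO3)c2OCOC)[C@H](CO[Si](C(C)C)(C(C)C)C(C)C)[C@@H](c2ccc(OCOC)cc2OCOC)C1 | intermediate
37 | (3S,4R,5S)-C4' phenol, C4 CH2OH | CC1=C[C@H](c2c(O)ccc(C3(C)OCCO3)c2OCOC)[C@H](CO)[C@@H](c2ccc(OCOC)cc2OCOC)C1 | intermediate
38 | (3S,4R,5S)-ring A bis(MOM) ether, C4 CH2OH | CC1=C[C@H](c2c(OCOC)ccc(C3(C)OCCO3)c2OCOC)[C@H](CO)[C@@H](c2ccc(OCOC)cc2OCOC)C1 | intermediate
39 | (3S,4R,5S)-C4 carbaldehyde | CC1=C[C@H](c2c(OCOC)ccc(C3(C)OCCO3)c2OCOC)[C@H](C=O)[C@@H](c2ccc(OCOC)cc2OCOC)C1 | intermediate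
40 | 3-bromo-2,6-bis(methoxymethoxy)phenyllithium | COCOc1ccc(Br)c(OCOC)c1[Li] | intermediate
41 | 1-bromo-3-iodo-2,4-bis(methoxymethoxy)benzene | COCOc1ccc(Br)c(OCOC)c1I | intermediate
42 | 3-methylbut-1-yne | CC(C)C#C | starting material
43 | (E)-4,4,5,5-tetramethyl-2-(3-methylbut-1-en-1-yl)-1,3,2-dioxaborolane | CC(C)/C=C/B1OC(C)(C)C(C)(C)O1 | intermediate
44 | 1-bromo-2,4-bis(methoxymethoxy)-3-[(E)-3-methylbut-1-en-1-yl]benzene | COCOc1ccc(Br)c(OCOC)c1/C=C/C(C)C | intermediate
45 | ring B aryllithium | COCOc1ccc([Li])c(OCOC)c1/C=C/C(C)C | intermediate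
46 | (3S,4R,5S)-C4 aryl carbinol (carbinol epimers) | CC1=C[C@H](c2c(OCOC)ccc(C3(C)OCCO3)c2OCOC)[C@H](C(O)c2ccc(OCOC)c(/C=C/C(C)C)c2OCOC)[C@@H](c2ccc(OCOC)cc2OCOC)C1 | intermediate
47 | (3S,4R,5S)-C4 aryl ketone, ring A ketal | CC1=C[C@H](c2c(OCOC)ccc(C3(C)OCCO3)c2OCOC)[C@H](C(=O)c2ccc(OCOC)c(/C=C/C(C)C)c2OCOC)[C@@H](c2ccc(OCOC)cc2OCOC)C1 | intermediate
48 | (3S,4R,5S)-diketone with C1' acetyl | CC1=C[C@H](c2c(OCOC)ccc(C(C)=O)c2OCOC)[C@H](C(=O)c2ccc(OCOC)c(/C=C/C(C)C)c2OCOC)[C@@H](c2ccc(OCOC)cc2OCOC)C1 | intermediate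
49 | 2,4-dihydroxybenzaldehyde | O=Cc1ccc(O)cc1O | starting material
50 | 2,4-bis(methoxymethoxy)benzaldehyde | COCOc1ccc(C=O)c(OCOC)c1 | intermediate
51 | lithium enolate of 48 | CC1=C[C@H](c2c(OCOC)ccc(C(=C)O[Li])c2OCOC)[C@H](C(=O)c2ccc(OCOC)c(/C=C/C(C)C)c2OCOC)[C@@H](c2ccc(OCOC)cc2OCOC)C1 | intermediate
52 | (3S,4R,5S)-aldol (carbinol epimers) | CC1=C[C@H](c2c(OCOC)ccc(C(=O)CC(O)c3ccc(OCOC)cc3OCOC)c2OCOC)[C@H](C(=O)c2ccc(OCOC)c(/C=C/C(C)C)c2OCOC)[C@@H](c2ccc(OCOC)cc2OCOC)C1 | intermediate
53 | mesylate of 52 | CC1=C[C@H](c2c(OCOC)ccc(C(=O)CC(OS(C)(=O)=O)c3ccc(OCOC)cc3OCOC)c2OCOC)[C@H](C(=O)c2ccc(OCOC)c(/C=C/C(C)C)c2OCOC)[C@@H](c2ccc(OCOC)cc2OCOC)C1 | intermediate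
54 | octakis(methoxymethyl) ether of artonin C | CC1=C[C@H](c2c(OCOC)ccc(C(=O)/C=C/c3ccc(OCOC)cc3OCOC)c2OCOC)[C@H](C(=O)c2ccc(OCOC)c(/C=C/C(C)C)c2OCOC)[C@@H](c2ccc(OCOC)cc2OCOC)C1 | intermediate
55 | octakis(trimethylsilyl) ether of artonin C | CC1=C[C@H](c2c(O[Si](C)(C)C)ccc(C(=O)/C=C/c3ccc(O[Si](C)(C)C)cc3O[Si](C)(C)C)c2O[Si](C)(C)C)[C@H](C(=O)c2ccc(O[Si](C)(C)C)c(/C=C/C(C)C)c2O[Si](C)(C)C)[C@@H](c2ccc(O[Si](C)(C)C)cc2O[Si](C)(C)C)C1 | intermediate
56 | artonin C, (3S,4R,5S) | CC1=C[C@H](c2c(O)ccc(C(=O)/C=C/c3ccc(O)cc3O)c2O)[C@H](C(=O)c2ccc(O)c(/C=C/C(C)C)c2O)[C@@H](c2ccc(O)cc2O)C1 | target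

## Count and risks

Total step count: 30.
Longest linear sequence: 20 steps (1, 2, 4, 5, 6, 8, 9, 10, 11, 16, 17, 18, 19, 20, 24, 25, 26, 28, 29, 30).

**Step 16 (key step).** The vinylketene may dimerise, or close to its own cyclobutenone, faster than it adds to the hindered alkyne carbon. Ring C may screen the light, and traces of acid may hydrolyse the ynol silyl ether or the ketal. The fallback sets out from 19 and 29 and comes back at 34; it joins the same carbons without irradiating the cyclohexene. Compound 19 would be silylated (TIPSCl, imidazole, DMF) to the primary triisopropylsilyl ether F1, which with n-BuLi and then LiOOt-Bu gives the lithium ynolate F2. Separately, 29 would be C-silylated (TIPSOTf, i-Pr2NEt, Et2O/hexane, 0 °C) to the alpha-silyl diazoketone F3, whose photochemical Wolff rearrangement gives the isolable (triisopropylsilyl)vinylketene F4. Addition of F2 to the carbonyl carbon of F4 (THF, −78 °C to rt) gives a 3-oxidodienylketene that undergoes the same six-electron closure. A 1,3 shift of silicon from C5' to the C4' oxygen, followed by protonation, then delivers 34.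

**Step 8.** The hindered ortho-alkoxyaryl nickel species may capture the C5 radical slowly, which would let hydrogen abstraction or radical dimerisation take over. Nickel may also bind the alkyne, and facial selectivity may erode. The fallback sets out from 12 and comes back at 17; it separates radical formation from C–C coupling. Phosphine-catalysed iododecarboxylation of 12 (LiI, PPh3 10 mol%, blue LED, acetone) would give the C5 iodide F5 as an epimer mixture. F5 would then be coupled with arylzinc chloride 16 under cobalt catalysis (CoCl2·2LiCl, TMEDA, THF, 0 °C to rt). This is a stereoconvergent Negishi coupling of secondary cyclic iodides that again places the aryl group anti to the C4 substituent.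

**Step 4.** The strong aluminium Lewis acid may oligomerise the dienyne, transfer an ethyl group or cleave the tert-butyl ester, and the endo or regiochemical preference may be insufficient. The fallback sets out from 5 and 4 and comes back at 18; it moves facial control from the auxiliary to a milder chiral catalyst. Acid 5 would be coupled as in step 3 with achiral 1,3-oxazolidin-2-one to give the achiral imide F6. Cycloaddition with 4 under Cu(SbF6)2 and (R,R)-2,2'-isopropylidenebis(4-tert-butyl-2-oxazoline) (10 mol%, CH2Cl2, rt) proceeds through a square-planar chelate. The tert-butyl group of that chelate covers the face that the benzyl group covers in 8, and the reaction gives the cycloadduct F7. The operations of steps 5, 6 and 8 then give the acid F8, the redox-active ester F9 and the arylated imide F10, and LiBH4 reduction of F10 gives 18.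

## Further compounds

F1 | step 16 | (3S,4R,5S)-terminal alkyne with C4 CH2OSi(i-Pr)3 | CC1=C[C@H](C#C)[C@H](CO[Si](C(C)C)(C(C)C)C(C)C)[C@@H](c2ccc(OCOC)cc2OCOC)C1
F2 | step 16 | lithium ynolate of F1 | CC1=C[C@H](C#CO[Li])[C@H](CO[Si](C(C)C)(C(C)C)C(C)C)[C@@H](c2ccc(OCOC)cc2OCOC)C1
F3 | step 16 | (E)-1-diazo-4-(2-methyl-1,3-dioxolan-2-yl)-1-(triisopropylsilyl)but-3-en-2-one | CC1(/C=C/C(=O)C(=[N+]=[N-])[Si](C(C)C)(C(C)C)C(C)C)OCCO1
F4 | step 16 | (E)-4-(2-methyl-1,3-dioxolan-2-yl)-2-(triisopropylsilyl)buta-1,3-dien-1-one | CC1(/C=C/C(=C=O)[Si](C(C)C)(C(C)C)C(C)C)OCCO1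
F5 | step 8 | C5 iodide (C5 epimers; C3 and C4 as in 12) | CC1=C[C@H](C#C[Si](C)(C)C)[C@H](C(=O)N2[C@@H](Cc3ccccc3)COC2=O)C(I)C1
F6 | step 4 | tert-butyl (E)-4-oxo-4-(2-oxo-1,3-oxazolidin-3-yl)but-2-enoate | CC(C)(C)OC(=O)/C=C/C(=O)N1CCOC1=O
F7 | step 4 | (3S,4S,5S)-cycloadduct with achiral imide | CC1=C[C@H](C#C[Si](C)(C)C)[C@H](C(=O)N2CCOC2=O)[C@@H](C(=O)OC(C)(C)C)C1
F8 | step 4 | (3S,4S,5S)-C5 acid with achiral imide | CC1=C[C@H](C#C[Si](C)(C)C)[C@H](C(=O)N2CCOC2=O)[C@@H](C(=O)O)C1
F9 | step 4 | (3S,4S,5S)-C5 N-phthalimidoyl ester with achiral imide | CC1=C[C@H](C#C[Si](C)(C)C)[C@H](C(=O)N2CCOC2=O)[C@@H](C(=O)ON2C(=O)c3ccccc3C2=O)C1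
F10 | step 4 | (3S,4R,5S)-C5 aryl compound with achiral imide | CC1=C[C@H](C#C[Si](C)(C)C)[C@H](C(=O)N2CCOC2=O)[C@@H](c2ccc(OCOC)cc2OCOC)C1
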